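The easy step first: a turnover needs carrier and time, so I read each run against loading times time, the dose (a normalised time axis), and a flask with less carrier takes longer on the clock to reach the same dose.

| flask | starting material | salt in the second phase | spent carrier | remark | time | volume of the second phase over the first |
|---|---|---|---|---|---|---|
| ash | 0.34 M | 1.1 equiv | 2.8 mol% | run made earlier |  |  |
| birch | 0.34 M | 1.1 equiv | 4.4 mol% | run made earlier |  |  |
| flask | 0.34 M | 1.10 equiv | 2 mol% |  | 25 min | 0.25 |

| run | time / min | starting material / % | target / % |
|---|---|---|---|
| ash | 3.00 | 87.0 | 13.3 |
| ash | 6.00 | 77.9 | 22.3 |
| ash | 10.0 | 69.3 | 29.8 |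
| ash | 12.0 | 66.6 | 34.0 |
| ash | 15.0 | 62.0 | 37.4 |
| ash | 20.0 | 57.3 | 42.2 |
| birch | 1.33 | 91.2 | 9.9 |
| birch | 4.00 | 76.3 | 23.7 |
| birch | 8.00 | 63.6 | 36.4 |
| birch | 10.0 | 59.4 | 40.3 |
| birch | 15.0 | 52.3 | 48.5 |
| birch | 20.0 | 46.3 | 53.8 |

(each reading ± 0.5 percentage points)

- in the second phase: salt in the second phase, spent salt in the second phase; everything else is in the first
- charges count per volume of the first phase; a concentration in a rate is the amount of a species over the volume of its own phase; every rate counts per litre of the first phase
- candidate steps: fresh carrier <-> dormant form; target + spent carrier -> spent catalyst; spent carrier + salt in the second phase <-> fresh carrier + spent salt in the second phase; starting material + fresh carrier -> target + spent carrier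
- the earlier runs hold the two phases in the same ratio of volumes as the flask asked about

- the species that holds most of what was charged as starting material, at 25 min (starting material / target)
- the largest share itself, whichever of these holds it, in percent of the starting material charged

To whoever takes over the bench: this flask holds starting material with 2 mol% of spent carrier, in contact with the salt in the second phase, and its dose at 25 min equals that of ash at 17.9 min and of birch at 11.4 min. Between their readings, ash has 59.3% of starting material left there and birch 57.5%, so the slower run stands 1.8 percentage points higher after 6.50 min more on the clock. I keep 0.00285 min⁻¹ as the clock penalty, the fraction of the charge left unreacted for each extra minute taken to the same dose, a reading that carries their scatter. This flask takes 7.10 min longer than ash, so when you come I expect 61.3% of starting material, still ahead of target. Leave the phase ratio at 0.25, because both runs were read at it.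

The forecast says starting material at 61%, holding that “Most of the slowing therefore looks conversion-linked”. The flask gives starting material at 61.2%, with target at 38.7%.

    fresh carrier ⇌ dormant form (K = 4.20, k = 0.00120 s⁻¹)
    target + spent carrier → spent catalyst (k = 0.00140 L mol⁻¹ s⁻¹)
    spent carrier + salt in the second phase ⇌ fresh carrier + spent salt in the second phase (K = 0.430, k = 0.0740 L mol⁻¹ s⁻¹)
    starting material + fresh carrier → target + spent carrier (k = 0.150 L mol⁻¹ s⁻¹)

Fresh carrier turns into dormant form with a half-life of 9.6 min, counted by the forward rate alone, which is shorter than the 25 min of this flask, and at that time dormant form holds 44.9% of the catalyst charged, more than the 6.18% in spent catalyst. The penalty carries to the neighbour with 1.2 mol% of spent carrier: its dose over 25 min matches ash at 10.7 min, where 68.3% is left, the penalty adds 4.1 points to make 72.4%, and that flask holds 72.3%.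

The earlier runs and the new flask come from a simulation on assumed constants; the scatter is artificial.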